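Amounts first: in the flask the other conformer is 9.09% of the charge, yet in the blue run, which is this flask followed so far, the isomer of the product holds 40.6% at 6.00 min while the other conformer reads 0%. So the isomer reads more than the other conformer's charge, and the difference has come from the substrate, the charge that the side product draws on too.

| flask | substrate | other conformer | catalyst | remark | time |
|---|---|---|---|---|---|
| blue | 0.10 M | 0.010 M | 0.34 mM | the very flask that is asked about, followed so far |  |
| green | 0.10 M | 0.015 M | 0.34 mM | run made earlier |  |
| flask | 0.10 M | 0.0100 M | 0.34 mM |  | 15 min |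

| run | time / min | side product / % | isomer of the product / % | substrate / % | other conformer / % | target / % |
|---|---|---|---|---|---|---|
| blue | 0.333 | 3.0 | 5.4 | 81.6 | 0.2 | 9.6 |
| blue | 1.00 | 10.5 | 13.4 | 59.2 | 0.6 | 16.4 |
| blue | 1.50 | 15.9 | 18.1 | 48.3 | 0 | 16.2 |
| blue | 2.50 | 23.5 | 26.3 | 34.7 | 0 | 15.2 |
| blue | 4.00 | 32.1 | 33.9 | 23.6 | 0.3 | 11.4 |
| blue | 5.00 | 34.1 | 37.1 | 18.9 | 0 | 8.5 |
| blue | 6.00 | 34.7 | 40.6 | 16.7 | 0 | 7.4 |
| green | 2.00 | 21.8 | 23.3 | 40.0 | 1.1 | 16.3 |
| green | 4.00 | 30.7 | 34.0 | 23.5 | 0.1 | 11.1 |
| green | 6.00 | 35.7 | 40.4 | 16.6 | 0.1 | 7.4 |
| green | 8.00 | 38.3 | 45.2 | 10.8 | 0 | 4.9 |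
| green | 10.0 | 39.8 | 48.7 | 7.5 | 0.5 | 4.1 |
| green | 12.0 | 39.7 | 50.5 | 6.1 | 0.5 | 3.7 |
| green | 15.0 | 40.8 | 53.3 | 4.2 | 0 | 1.9 |

(standard deviation of a reading: 0.5 percentage points)

- the largest share of what was charged as substrate and other conformer together, at 15 min belongs to (other conformer / side product / target / substrate / isomer of the product)
- the largest share itself, whichever of these holds it, in percent of the substrate and other conformer together charged

- percentages count the substrate that a species holds: one side product counts as two

In the blue run, from 1.50 min to 4.00 min, the isomer's gain reads 0.975 times the side product's gain, at a mean target share of 13.8%. I multiply the two, taking the side product's gain as proportional to target, and get 13.5%, the crossing share: the target share at which both gain equally, a selectivity factor in another form. At this catalyst charge, the side product gains faster above it and the isomer below it.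

To test whether one number is enough, I take the green run from 4.00 min to 15.0 min. Its mean target, 6.50%, is half as high, and its ratio of gains, 1.91, is twice as large, so the crossing share reads 12.4% in the green run. At 6.00 min blue's target reads 7.4%, lower than the crossing share, and its isomer already reads 40.6% against 34.7% of side product, so I expect the isomer to lead in the flask at 15 min.

The forecast says isomer of the product, 53%: “The green curve can therefore stand in for blue's future”.

The flask gives isomer of the product, 53.8%.

    substrate + target → side product (k = 0.0950 L mol⁻¹ s⁻¹)
    substrate ⇌ other conformer (K = 0.00180, k = 0.0370 s⁻¹)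
    substrate + catalyst ⇌ catalyst + target (K = 0.440, k = 21.0 L mol⁻¹ s⁻¹)
    catalyst + other conformer → catalyst + isomer of the product (k = 5200 L mol⁻¹ s⁻¹)

Catalyst at 0.274 mM moves that isomer share by 5 points. With target at 1.99%, the crossing share puts the isomer's gain at 6.78 times the side product's gain at the end of the flask.

For the neighbour flask with catalyst at 2.0 × 10⁻⁴ M, I scale the crossing share by the catalyst ratio, the isomer step carrying catalyst in these equations and the side-product step not, and get 7.92%, lower than the flask's, so I expect the side product to keep gaining faster down to a lower target share. That neighbour flask computes to side product 47.9% against isomer 41.7% at 15 min.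

(The data stem from a simulated flask with made-up constants.)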